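The route rests on disconnecting ring C of the epigallocatechin half at the two bonds that leave ring A, O1–C8a and C4–C4a. These carbons are ortho neighbours and C4a sits beside the C5 oxygen, so an aryne C4a≡C8a is polarised to take oxygen at C8a and to carry the carbanion at C4a. In one operation the potassium alkoxide of a syn-aldol-derived 1-aryl-2-benzyloxy-3-tosyloxypropanol adds to 3-benzyloxy-5-bromobenzyne and the aryl anion displaces the tosylate, closing the pyran with both stereocentres untouched. The C7 bromide is then coupled to the 4'-phenol of a separately made gallocatechin half and all benzyl ethers are removed.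

Key step: step 7

Assumption: the two enantiomeric glycolate imides used in steps 1 and 10 are taken as purchasable; each is otherwise one N-acylation away from the commercial oxazolidinone.

**Lower partner (C2–C3–C4 and ring B)**

Step 1
Reactants: 1 3,4,5-tris(benzyloxy)benzaldehyde; 2 (S)-4-benzyl-3-[(benzyloxy)acetyl]oxazolidin-2-one
Product: 4 (4S)-4-benzyl-3-{(2S,3R)-2-(benzyloxy)-3-hydroxy-3-[3,4,5-tris(benzyloxy)phenyl]propanoyl}oxazolidin-2-one, via boron enolate 3 (not isolated)
Conditions: Bu2BOTf, Et3N, CH2Cl2, −78 → 0 °C; then 1, −78 → 0 °C; pH 7 buffer, MeOH, H2O2, 0 °C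
Reagents that add atoms: none
Why: Evans syn-aldol reaction, in which the Z-boron enolate 3 should react through a Zimmerman–Traxler transition state on the face away from the auxiliary benzyl group and so set the (2S,3R) syn pair that becomes C3 and C2 of the lower flavan.

Step 2
Reactants: 4 the syn-aldol imide
Product: 5 (1R,2R)-2-(benzyloxy)-1-[3,4,5-tris(benzyloxy)phenyl]propane-1,3-diol
Conditions: LiBH4, H2O (1 equiv), THF/Et2O, 0 °C
Reagents that add atoms: none
Why: Reductive cleavage of the N-acyl oxazolidinone by LiBH4 should give the primary alcohol and release the auxiliary without touching either stereocentre or the benzyl ethers.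

Step 3
Reactants: 5 the 1,3-diol
Product: 6 (2R,3R)-2-(benzyloxy)-3-hydroxy-3-[3,4,5-tris(benzyloxy)phenyl]propyl 4-methylbenzenesulfonate
Conditions: TsCl, Et3N, DMAP (cat.), CH2Cl2, 0 °C
Reagents that add atoms: 4-toluenesulfonyl chloride, Cc1ccc(cc1)S(=O)(=O)Cl
Why: Selective sulfonylation, since the unhindered primary hydroxyl should react much faster than the hindered secondary benzylic one.

**Aryne precursor (ring A of the lower half)**

Step 4
Reactants: 7 5-bromobenzene-1,3-diol
Product: 8 5-bromo-2-iodobenzene-1,3-diol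
Conditions: I2, NaHCO3, H2O/THF, 0 °C → rt
Reagents that add atoms: iodine, II
Why: Electrophilic aromatic iodination under the aqueous hydrogencarbonate conditions that place iodine between the two hydroxyls of resorcinol, the two alternative sites being further shielded here by the bromine.

Step 5
Reactants: 8 5-bromo-2-iodobenzene-1,3-diol
Product: 11 5-bromo-3-hydroxy-2-(trimethylsilyl)phenyl trifluoromethanesulfonate, via bis-silyl ether 9 (not isolated), via silyl ether triflate 10 (not isolated)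
Conditions: HMDS, THF, reflux, then evaporation; n-BuLi, THF, −78 °C; Tf2O, −78 → 0 °C; aq. citric acid, MeOH, rt
Reagents that add atoms: hexamethyldisilazane, C[Si](C)(C)N[Si](C)(C)C; trifluoromethanesulfonic anhydride, O=S(=O)(OS(=O)(=O)C(F)(F)F)C(F)(F)F
Why: O-silylation, iodine–lithium exchange (faster than bromine–lithium exchange at −78 °C) and retro-Brook 1,3 O→C silyl migration should move one silyl group to carbon and leave one lithium phenoxide for Tf2O, so the symmetric resorcinol is desymmetrised without statistics and the remaining aryl silyl ether is lost on acidic work-up.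

Step 6
Reactants: 11 the hydroxy silyl triflate
Product: 12 3-(benzyloxy)-5-bromo-2-(trimethylsilyl)phenyl trifluoromethanesulfonate
Conditions: BnOH, PPh3, DIAD, THF, 0 °C → rt
Reagents that add atoms: benzyl alcohol, OCc1ccccc1
Why: Mitsunobu etherification of the acidic phenol under neutral conditions, chosen because carbonate bases could set off the o-silylaryl triflate.

**Key annulation**

Step 7
Reactants: 6 the hydroxy tosylate; 12 the o-silylaryl triflate
Product: 16 (2R,3R)-3,5-bis(benzyloxy)-7-bromo-2-[3,4,5-tris(benzyloxy)phenyl]chromane, via potassium alkoxide 13 (not isolated), via aryne 14 (not isolated), via aryl carbanion 15 (not isolated)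
Conditions: KH, 18-crown-6, THF, −20 °C; then 12, KF, −20 °C → rt
Reagents that add atoms: none
Why: Proposed new method: KF removes the trimethylsilyl group of 12 with loss of triflate to give aryne 14, alkoxide 13 adds to it and the resulting aryl carbanion 15 displaces the primary tosylate within the same molecule. The closest known reaction types are the aryne annulation of salicylates to xanthones (nucleophilic addition to an aryne followed by intramolecular capture of the aryl anion) and the Parham cycloalkylation of aryllithiums that carry a tethered alkyl halide or sulfonate; capture of an aryne-derived carbanion by the sp3 sulfonate of an aliphatic alkoxide is the untested element. Ring C closes in the 6-exo-tet mode at an unbranched CH2. No stereocentre is created, because C2 keeps its C–O bond and C3 is a spectator, so the syn pair from the aldol becomes the 2,3-cis (2R,3R) array. The step needs oxygen to enter at the aryne carbon remote from the benzyloxy group, which the inductive polarisation and bond-angle distortion caused by that oxygen substituent beside the triple bond should secure (the carbanion develops ortho to it, and the bromine two positions away has only a minor influence). It also needs alkylation to outrun protonation, oxetane closure and fluoride attack on the tosylate, which the preformed alkoxide (no O–H), the aprotic medium, the low temperature and the benzyl group on the C3 oxygen (no epoxide or Payne pathway) are meant to secure.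

**Upper half (gallocatechin unit with free 4'-OH)**

Step 8
Reactants: 17 3,4,5-trihydroxybenzaldehyde
Product: 18 4-(allyloxy)-3,5-dihydroxybenzaldehyde
Conditions: allyl bromide (1 equiv), NaHCO3, DMF, 40 °C
Reagents that add atoms: allyl bromide, C=CCBr
Why: Williamson etherification under weak base, in which only the 4-hydroxyl, para to the formyl group and the most acidic, should be ionised and alkylated.

Step 9
Reactants: 18 4-(allyloxy)-3,5-dihydroxybenzaldehyde
Product: 19 4-(allyloxy)-3,5-bis(benzyloxy)benzaldehyde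
Conditions: BnBr, K2CO3, DMF, rt
Reagents that add atoms: benzyl bromide, BrCc1ccccc1
Why: Williamson benzylation of the two remaining phenols.

Step 10
Reactants: 19 4-(allyloxy)-3,5-bis(benzyloxy)benzaldehyde; 20 (R)-4-benzyl-3-[(benzyloxy)acetyl]oxazolidin-2-one
Product: 22 (4R)-4-benzyl-3-{(2R,3S)-3-[4-(allyloxy)-3,5-bis(benzyloxy)phenyl]-2-(benzyloxy)-3-hydroxypropanoyl}oxazolidin-2-one, via boron enolate 21 (not isolated)
Conditions: Bu2BOTf, Et3N, CH2Cl2, −78 → 0 °C; then 19, −78 → 0 °C; pH 7 buffer, MeOH, H2O2, 0 °C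
Reagents that add atoms: none
Why: Evans syn-aldol reaction with the enantiomeric auxiliary, which should give the mirror-image (2R,3S) syn pair by the same Zimmerman–Traxler control.

Step 11
Reactants: 22 the syn-aldol imide
Product: 23 (1S,2S)-1-[4-(allyloxy)-3,5-bis(benzyloxy)phenyl]-2-(benzyloxy)propane-1,3-diol
Conditions: LiBH4, H2O (1 equiv), THF/Et2O, 0 °C
Reagents that add atoms: none
Why: Reductive cleavage of the N-acyl oxazolidinone by LiBH4, as in step 2, with the allyl and benzyl ethers inert.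

Step 12
Reactants: 23 the 1,3-diol
Product: 24 (2S,3S)-3-[4-(allyloxy)-3,5-bis(benzyloxy)phenyl]-2-(benzyloxy)-3-hydroxypropyl 4-methylbenzenesulfonate
Conditions: TsCl, Et3N, DMAP (cat.), CH2Cl2, 0 °C
Reagents that add atoms: 4-toluenesulfonyl chloride, Cc1ccc(cc1)S(=O)(=O)Cl
Why: Selective sulfonylation of the primary hydroxyl over the hindered benzylic one.

Step 13
Reactants: 25 3,5-bis(benzyloxy)phenol
Product: 26 3,5-bis(benzyloxy)-2-bromophenol
Conditions: NBS, CH2Cl2, −78 → 0 °C
Reagents that add atoms: N-bromosuccinimide, O=C1CCC(=O)N1Br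
Why: Electrophilic aromatic bromination, which in a non-polar solvent at low temperature should go ortho to the free hydroxyl because the site between the two benzyloxy groups is more hindered.

Step 14
Reactants: 24 the hydroxy tosylate; 26 3,5-bis(benzyloxy)-2-bromophenol
Product: 27 (2S,3R)-3-[4-(allyloxy)-3,5-bis(benzyloxy)phenyl]-2-(benzyloxy)-3-[3,5-bis(benzyloxy)-2-bromophenoxy]propyl 4-methylbenzenesulfonate
Conditions: PPh3, DIAD, toluene, 0 °C → rt
Reagents that add atoms: none
Why: Mitsunobu etherification, in which SN2 displacement of the activated benzylic oxygen by the phenoxide should invert the carbinol centre to (R) and turn the syn pair into the anti pair needed for a 2,3-trans flavan.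

Step 15
Reactants: 27 the bromoaryl ether tosylate
Product: 29 (2R,3S)-2-[4-(allyloxy)-3,5-bis(benzyloxy)phenyl]-3,5,7-tris(benzyloxy)chromane, via aryllithium 28 (not isolated)
Conditions: n-BuLi, THF, −78 → 0 °C
Reagents that add atoms: none
Why: Parham cycloalkylation, in which bromine–lithium exchange gives aryllithium 28 that should close the pyran by 6-exo-tet displacement of the primary tosylate with no change at either stereocentre.

Step 16
Reactants: 29 the allyl-protected flavan
Product: 30 2,6-bis(benzyloxy)-4-[(2R,3S)-3,5,7-tris(benzyloxy)chroman-2-yl]phenol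
Conditions: Pd(PPh3)4 (cat.), morpholine, THF, rt
Reagents that add atoms: none
Why: Palladium-catalysed deallylation of Tsuji–Trost type, in which the π-allyl complex is trapped by morpholine, should free only the 4'-phenol and leave the benzyl ethers.

**Union and deprotection**

Step 17
Reactants: 16 the 7-bromoflavan; 30 the 4'-phenol
Product: 31 (2R,3R)-3,5-bis(benzyloxy)-7-{2,6-bis(benzyloxy)-4-[(2R,3S)-3,5,7-tris(benzyloxy)chroman-2-yl]phenoxy}-2-[3,4,5-tris(benzyloxy)phenyl]chromane
Conditions: CuI (cat.), picolinic acid (cat.), K3PO4, DMSO, 90 °C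
Reagents that add atoms: none
Why: Ullmann-type copper-catalysed diaryl ether synthesis with the picolinic acid ligand system suited to phenols that carry two ortho substituents, helped by the unhindered bromide of 16 and involving no stereocentre.

Step 18
Reactants: 31 the decabenzyl ether
Product: 32 (2R,3R)-7-{2,6-dihydroxy-4-[(2R,3S)-3,5,7-trihydroxychroman-2-yl]phenoxy}-2-(3,4,5-trihydroxyphenyl)chromane-3,5-diol (CNP0298095.1)
Conditions: H2 (1 atm), Pd(OH)2/C, THF/MeOH, rt
Reagents that add atoms: none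
Why: Hydrogenolysis of all ten benzyl ethers under neutral conditions should leave the two chroman C2–O bonds and the four stereocentres intact.

**Compound list**

1 | 3,4,5-tris(benzyloxy)benzaldehyde | O=Cc1cc(OCc2ccccc2)c(OCc2ccccc2)c(OCc2ccccc2)c1 | starting material
2 | (S)-4-benzyl-3-[(benzyloxy)acetyl]oxazolidin-2-one | O=C(COCc1ccccc1)N1C(=O)OC[C@@H]1Cc1ccccc1 | starting material
3 | dibutylboron Z-enolate of 2 | CCCCB(CCCC)O/C(=C\OCc1ccccc1)N1C(=O)OC[C@@H]1Cc1ccccc1 | intermediate
4 | (4S)-4-benzyl-3-{(2S,3R)-2-(benzyloxy)-3-hydroxy-3-[3,4,5-tris(benzyloxy)phenyl]propanoyl}oxazolidin-2-one | O[C@H](c1cc(OCc2ccccc2)c(OCc2ccccc2)c(OCc2ccccc2)c1)[C@H](OCc1ccccc1)C(=O)N1C(=O)OC[C@@H]1Cc1ccccc1 | intermediate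
5 | (1R,2R)-2-(benzyloxy)-1-[3,4,5-tris(benzyloxy)phenyl]propane-1,3-diol | O[C@H](c1cc(OCc2ccccc2)c(OCc2ccccc2)c(OCc2ccccc2)c1)[C@H](OCc1ccccc1)CO | intermediate
6 | (2R,3R)-2-(benzyloxy)-3-hydroxy-3-[3,4,5-tris(benzyloxy)phenyl]propyl 4-methylbenzenesulfonate | O[C@H](c1cc(OCc2ccccc2)c(OCc2ccccc2)c(OCc2ccccc2)c1)[C@H](OCc1ccccc1)COS(=O)(=O)c1ccc(C)cc1 | intermediate
7 | 5-bromobenzene-1,3-diol | Oc1cc(O)cc(Br)c1 | starting material
8 | 5-bromo-2-iodobenzene-1,3-diol | Oc1cc(Br)cc(O)c1I | intermediate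
9 | 5-bromo-2-iodo-1,3-bis(trimethylsilyloxy)benzene | C[Si](C)(C)Oc1cc(Br)cc(O[Si](C)(C)C)c1I | intermediate
10 | 5-bromo-2-(trimethylsilyl)-3-(trimethylsilyloxy)phenyl trifluoromethanesulfonate | C[Si](C)(C)Oc1cc(Br)cc(OS(=O)(=O)C(F)(F)F)c1[Si](C)(C)C | intermediate
11 | 5-bromo-3-hydroxy-2-(trimethylsilyl)phenyl trifluoromethanesulfonate | Oc1cc(Br)cc(OS(=O)(=O)C(F)(F)F)c1[Si](C)(C)C | intermediate
12 | 3-(benzyloxy)-5-bromo-2-(trimethylsilyl)phenyl trifluoromethanesulfonate | C[Si](C)(C)c1c(OCc2ccccc2)cc(Br)cc1OS(=O)(=O)C(F)(F)F | intermediate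
13 | potassium alkoxide of 6 | [K+].[O-][C@H](c1cc(OCc2ccccc2)c(OCc2ccccc2)c(OCc2ccccc2)c1)[C@H](OCc1ccccc1)COS(=O)(=O)c1ccc(C)cc1 | intermediate
14 | 3-(benzyloxy)-5-bromobenzyne | BrC1=CC#CC(OCc2ccccc2)=C1 | intermediate
15 | potassium 2-(benzyloxy)-4-bromo-6-{(1R,2R)-2-(benzyloxy)-3-(tosyloxy)-1-[3,4,5-tris(benzyloxy)phenyl]propoxy}benzenide | [K+].[c-]1c(OCc2ccccc2)cc(Br)cc1O[C@H](c1cc(OCc2ccccc2)c(OCc2ccccc2)c(OCc2ccccc2)c1)[C@H](OCc1ccccc1)COS(=O)(=O)c1ccc(C)cc1 | intermediate
16 | (2R,3R)-3,5-bis(benzyloxy)-7-bromo-2-[3,4,5-tris(benzyloxy)phenyl]chromane | Brc1cc(OCc2ccccc2)c2c(c1)O[C@H](c1cc(OCc3ccccc3)c(OCc3ccccc3)c(OCc3ccccc3)c1)[C@H](OCc1ccccc1)C2 | intermediate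
17 | 3,4,5-trihydroxybenzaldehyde | O=Cc1cc(O)c(O)c(O)c1 | starting material
18 | 4-(allyloxy)-3,5-dihydroxybenzaldehyde | O=Cc1cc(O)c(OCC=C)c(O)c1 | intermediate
19 | 4-(allyloxy)-3,5-bis(benzyloxy)benzaldehyde | O=Cc1cc(OCc2ccccc2)c(OCC=C)c(OCc2ccccc2)c1 | intermediate
20 | (R)-4-benzyl-3-[(benzyloxy)acetyl]oxazolidin-2-one | O=C(COCc1ccccc1)N1C(=O)OC[C@H]1Cc1ccccc1 | starting material
21 | dibutylboron Z-enolate of 20 | CCCCB(CCCC)O/C(=C\OCc1ccccc1)N1C(=O)OC[C@H]1Cc1ccccc1 | intermediate
22 | (4R)-4-benzyl-3-{(2R,3S)-3-[4-(allyloxy)-3,5-bis(benzyloxy)phenyl]-2-(benzyloxy)-3-hydroxypropanoyl}oxazolidin-2-one | O[C@@H](c1cc(OCc2ccccc2)c(OCC=C)c(OCc2ccccc2)c1)[C@@H](OCc1ccccc1)C(=O)N1C(=O)OC[C@H]1Cc1ccccc1 | intermediate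
23 | (1S,2S)-1-[4-(allyloxy)-3,5-bis(benzyloxy)phenyl]-2-(benzyloxy)propane-1,3-diol | O[C@@H](c1cc(OCc2ccccc2)c(OCC=C)c(OCc2ccccc2)c1)[C@@H](OCc1ccccc1)CO | intermediate
24 | (2S,3S)-3-[4-(allyloxy)-3,5-bis(benzyloxy)phenyl]-2-(benzyloxy)-3-hydroxypropyl 4-methylbenzenesulfonate | O[C@@H](c1cc(OCc2ccccc2)c(OCC=C)c(OCc2ccccc2)c1)[C@@H](OCc1ccccc1)COS(=O)(=O)c1ccc(C)cc1 | intermediate
25 | 3,5-bis(benzyloxy)phenol | Oc1cc(OCc2ccccc2)cc(OCc2ccccc2)c1 | starting material
26 | 3,5-bis(benzyloxy)-2-bromophenol | Oc1cc(OCc2ccccc2)cc(OCc2ccccc2)c1Br | intermediate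
27 | (2S,3R)-3-[4-(allyloxy)-3,5-bis(benzyloxy)phenyl]-2-(benzyloxy)-3-[3,5-bis(benzyloxy)-2-bromophenoxy]propyl 4-methylbenzenesulfonate | Brc1c(OCc2ccccc2)cc(OCc2ccccc2)cc1O[C@H](c1cc(OCc2ccccc2)c(OCC=C)c(OCc2ccccc2)c1)[C@@H](OCc1ccccc1)COS(=O)(=O)c1ccc(C)cc1 | intermediate
28 | aryllithium from 27 (lithium in place of bromine) | [Li]c1c(OCc2ccccc2)cc(OCc2ccccc2)cc1O[C@H](c1cc(OCc2ccccc2)c(OCC=C)c(OCc2ccccc2)c1)[C@@H](OCc1ccccc1)COS(=O)(=O)c1ccc(C)cc1 | intermediate
29 | (2R,3S)-2-[4-(allyloxy)-3,5-bis(benzyloxy)phenyl]-3,5,7-tris(benzyloxy)chromane | C=CCOc1c(OCc2ccccc2)cc(cc1OCc1ccccc1)[C@H]1Oc2cc(OCc3ccccc3)cc(OCc3ccccc3)c2C[C@@H]1OCc1ccccc1 | intermediate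
30 | 2,6-bis(benzyloxy)-4-[(2R,3S)-3,5,7-tris(benzyloxy)chroman-2-yl]phenol | Oc1c(OCc2ccccc2)cc(cc1OCc1ccccc1)[C@H]1Oc2cc(OCc3ccccc3)cc(OCc3ccccc3)c2C[C@@H]1OCc1ccccc1 | intermediate
31 | (2R,3R)-3,5-bis(benzyloxy)-7-{2,6-bis(benzyloxy)-4-[(2R,3S)-3,5,7-tris(benzyloxy)chroman-2-yl]phenoxy}-2-[3,4,5-tris(benzyloxy)phenyl]chromane | C(c5ccccc5)Oc1cc(OCc5ccccc5)c2c(c1)O[C@H](c1cc(OCc5ccccc5)c(Oc3cc(OCc5ccccc5)c4c(c3)O[C@H](c3cc(OCc5ccccc5)c(OCc5ccccc5)c(OCc5ccccc5)c3)[C@H](OCc5ccccc5)C4)c(OCc5ccccc5)c1)[C@@H](OCc5ccccc5)C2 | intermediate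
32 | (2R,3R)-7-{2,6-dihydroxy-4-[(2R,3S)-3,5,7-trihydroxychroman-2-yl]phenoxy}-2-(3,4,5-trihydroxyphenyl)chromane-3,5-diol | Oc1cc(O)c2c(c1)O[C@H](c1cc(O)c(Oc3cc(O)c4c(c3)O[C@H](c3cc(O)c(O)c(O)c3)[C@H](O)C4)c(O)c1)[C@@H](O)C2 | target

**Count and risks**

Total step count: 18. Longest linear sequence: 10 steps (steps 8, 9, 10, 11, 12, 14, 15, 16, 17, 18).

Steps most likely to fail:

Step 7 (bears the label). The aryl carbanion may be protonated before it alkylates. The alkoxide may also close onto its own tosylate or fragment before it meets the aryne. The fallback forms the C–O and C–C bonds one after the other by known reactions; it sets out from 6 and 8 and comes back at 16. Mitsunobu esterification of 6 with 4-nitrobenzoic acid (PPh3, DIAD, THF) should invert the carbinol and give (1S,2R)-2-(benzyloxy)-3-(tosyloxy)-1-[3,4,5-tris(benzyloxy)phenyl]propyl 4-nitrobenzoate F1. Mild methanolysis (K2CO3 cat., MeOH/THF, 0 °C) should then give the anti alcohol (2R,3S)-2-(benzyloxy)-3-hydroxy-3-[3,4,5-tris(benzyloxy)phenyl]propyl 4-methylbenzenesulfonate F2. Separately, 8 is monobenzylated (BnBr, 1 equiv, K2CO3, acetone) to 3-(benzyloxy)-5-bromo-2-iodophenol F3. Mitsunobu etherification of F2 with F3 inverts the carbinol once more and should give (2R,3R)-2-(benzyloxy)-3-[3-(benzyloxy)-5-bromo-2-iodophenoxy]-3-[3,4,5-tris(benzyloxy)phenyl]propyl 4-methylbenzenesulfonate F4. Iodine–lithium exchange (n-BuLi, THF, −100 °C, selective over the aryl bromide) and Parham cycloalkylation on warming then close ring C to 16.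

Step 17. Ligand exchange and C–O bond formation at copper may be slow with the doubly ortho-substituted phenoxide, so that protodebromination of 16 and oxidative degradation of the electron-rich phenol compete. The fallback replaces the Ullmann coupling by an oxidative boron-based coupling; it sets out from 16 and comes back at 31. Bromine–lithium exchange (n-BuLi, THF, −78 °C), B(OiPr)3 and aqueous acid should give [(2R,3R)-3,5-bis(benzyloxy)-2-[3,4,5-tris(benzyloxy)phenyl]chroman-7-yl]boronic acid F5. Chan–Lam coupling of F5 with 30 (Cu(OAc)2, pyridine, 4 Å molecular sieves, air, CH2Cl2, rt) then gives 31.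

Step 5. Bromine–lithium exchange may compete with iodine–lithium exchange, or both silyl groups may be transferred or lost, which would erase the desymmetrisation. The fallback desymmetrises before the silyl migration and follows the classical o-halophenol sequence; it sets out from 8 and comes back at 12, so step 6 is not needed. Monobenzylation of 8 (BnBr, 1 equiv, K2CO3, acetone) gives 3-(benzyloxy)-5-bromo-2-iodophenol F3, the compound already used in the first fallback. HMDS (THF, reflux) gives [3-(benzyloxy)-5-bromo-2-iodophenoxy]trimethylsilane F6. n-BuLi (THF, −78 °C; iodine–lithium exchange and retro-Brook migration) followed by Tf2O should then give 12.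

Further compounds
F1 | step 7 | (1S,2R)-2-(benzyloxy)-3-(tosyloxy)-1-[3,4,5-tris(benzyloxy)phenyl]propyl 4-nitrobenzoate | O=C(O[C@@H](c1cc(OCc2ccccc2)c(OCc2ccccc2)c(OCc2ccccc2)c1)[C@H](OCc1ccccc1)COS(=O)(=O)c1ccc(C)cc1)c1ccc(cc1)[N+](=O)[O-]
F2 | step 7 | (2R,3S)-2-(benzyloxy)-3-hydroxy-3-[3,4,5-tris(benzyloxy)phenyl]propyl 4-methylbenzenesulfonate | O[C@@H](c1cc(OCc2ccccc2)c(OCc2ccccc2)c(OCc2ccccc2)c1)[C@H](OCc1ccccc1)COS(=O)(=O)c1ccc(C)cc1
F3 | step 7 | 3-(benzyloxy)-5-bromo-2-iodophenol | Oc1cc(Br)cc(OCc2ccccc2)c1I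
F4 | step 7 | (2R,3R)-2-(benzyloxy)-3-[3-(benzyloxy)-5-bromo-2-iodophenoxy]-3-[3,4,5-tris(benzyloxy)phenyl]propyl 4-methylbenzenesulfonate | Brc1cc(OCc2ccccc2)c(I)c(c1)O[C@H](c1cc(OCc2ccccc2)c(OCc2ccccc2)c(OCc2ccccc2)c1)[C@H](OCc1ccccc1)COS(=O)(=O)c1ccc(C)cc1
F5 | step 17 | [(2R,3R)-3,5-bis(benzyloxy)-2-[3,4,5-tris(benzyloxy)phenyl]chroman-7-yl]boronic acid | OB(O)c1cc(OCc2ccccc2)c2c(c1)O[C@H](c1cc(OCc3ccccc3)c(OCc3ccccc3)c(OCc3ccccc3)c1)[C@H](OCc1ccccc1)C2
F6 | step 5 | [3-(benzyloxy)-5-bromo-2-iodophenoxy]trimethylsilane | C[Si](C)(C)Oc1cc(Br)cc(OCc2ccccc2)c1I
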